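## Plan

1. Retrosynthesis: remove the C6 ester, the 8,9-epoxide and the C7 hydroxyl (back to dauc-8-ene-4β,6α-diol), then the C5–H/C6–O pair and the C4–C11 bond (back to a bicyclic dienone ester), then cut C7–C8 and C10–C1 of the seven-membered ring.
2. Enabling feature: the seven-membered ring holds the quaternary C1 next to C10 and, behind the epoxide, an 8,9-alkene. Together with a 5,6-alkene this is a cyclohepta-1,4-diene, the product pattern of a vinylcarbenoid C8–C9–C10 joined to the ends (C7, C1) of the diene C7=C6–C5=C1 of a 2-vinylcyclopentenone.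
3. Forward order: the cyclopentenone ring is bought, the seven-membered ring is closed in step 3, then C4, C5/C6, the C8 methyl and isopropyl groups, the C7 oxygen, the aroyl ester and the epoxide follow.
4. Stereochemistry: C1 comes from a chiral dirhodium catalyst, relayed through a boat Cope shift; C4 from carbonyl addition opposite the C1 methyl; C5 and C6 from borane delivered intramolecularly by the 4α-isopropenyl group; C7 from hydride delivered by the C6 hydroxyl; the epoxide forms opposite the C7 silyl ether and the C1 methyl.

Key step: step 3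

Remark on numbering: daucane numbering is used (C1 quaternary methyl carbon, C4 carbinol with isopropyl C11–C13, C5 ring-fusion CH, C6 acyloxy carbon, C7 carbinol, C8/C9 epoxide with C14 methyl on C8, C10 CH2, C15 methyl on C1); β is the face of C15, α the opposite face.
Remark on the catalyst: the prolinate catalyst family is taken to induce as it does with terminal alkenes (the S-catalyst giving the (1S,2S)-cyclopropane from styrene and a vinyldiazoacetate); on that basis the S-catalyst is assigned to cyclopropane 6.

## Route

Step 1
Reactants: 1 2-bromo-3-methylcyclopent-2-en-1-one; 2 potassium vinyltrifluoroborate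
Product: 3 3-methyl-2-vinylcyclopent-2-en-1-one
Conditions: PdCl2(dppf) (3 mol %), Cs2CO3, THF/H2O 9:1, 70 °C; stored cold, used promptly
Reagents that add atoms: none
Why: Suzuki–Miyaura coupling of an α-bromoenone with a vinyltrifluoroborate is a standard sp2–sp2 coupling; the cross-conjugated dienone can dimerise and is therefore not stored.

Step 2
Reactants: 4 methyl but-3-enoate
Product: 5 methyl 2-diazobut-3-enoate
Conditions: 4-acetamidobenzenesulfonyl azide, DBU, MeCN, 0 °C; kept cold, used the same day
Reagents that add atoms: 4-acetamidobenzenesulfonyl azide, CC(=O)Nc1ccc(cc1)S(=O)(=O)N=[N+]=[N-]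
Why: Regitz diazo transfer onto the doubly activated (allylic, α to the ester) methylene gives the vinyldiazoacetate; it is used cold because it slowly cyclises to a pyrazole.

Step 3
Reactants: 3 3-methyl-2-vinylcyclopent-2-en-1-one; 5 methyl 2-diazobut-3-enoate
Product: 7 methyl (8aR)-8a-methyl-3-oxo-1,2,3,5,8,8a-hexahydroazulene-6-carboxylate, via cis-divinylcyclopropane 6 (not isolated)
Conditions: Rh2(S-DOSP)4 (1 mol %; the tetrakis[(S)-N-(4-dodecylphenylsulfonyl)prolinate] of divalent rhodium), slow addition of 5, pentane/PhMe, −40 °C → rt; then PhMe, 100 °C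
Reagents that add atoms: none
Why: Proposed new method: the catalyst turns 5 into a donor–acceptor vinylcarbenoid that cyclopropanates the monosubstituted vinyl group of 3 (C7–C8 bond) to give cis-divinylcyclopropane 6, which on heating undergoes a [3,3] shift that breaks C6–C8 and forms C10–C1. The closest known reaction type is the tandem cyclopropanation/Cope rearrangement (formal (4+3) cycloaddition) of vinyldiazoacetates with 1,3-dienes, which has not been shown for a 2-vinylcycloalkenone whose far terminus is a fully substituted ring carbon with an inward methyl. The seven-membered ring closes sigmatropically through a boat transition state, which makes both ring alkenes cis and gives the 1,4-cycloheptadiene. C1 is the only new stereocentre: the catalyst fixes the (1S,2S) configuration of 6 and the stereospecific boat shift relays it to (R)-C1. The step needs site selectivity for the vinyl group over the tetrasubstituted enone alkene and the carbonyl, and a cis arrangement of the two alkenyl groups on the cyclopropane; the first is secured because the vinyl group is the only unhindered, electron-sufficient π-bond, the second by the known preference of vinylcarbenoids to place the alkene substituent cis to the carbenoid vinyl group. The inward methyl raises the Cope barrier, hence the thermal second stage.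

Step 4
Reactants: 7 cycloadduct dienone ester
Product: 9 4-O-trimethylsilyl ether of the 4β-hydroxy-4α-isopropenyl adduct, via tertiary alcohol 8 (not isolated)
Conditions: CeCl3, CH2=C(CH3)MgBr, THF, −78 °C; aq. NH4Cl; crude + 1-(trimethylsilyl)imidazole, CH2Cl2, rt
Reagents that add atoms: isopropenylmagnesium bromide, C=C(C)[Mg]Br; 1-(trimethylsilyl)imidazole, C[Si](C)(C)n1ccnc1
Why: The weakly basic organocerium adds 1,2 to the enone carbonyl without touching the ester or the doubly allylic C7–H, and is expected to approach C4 from the α-face opposite the angular C15 methyl (4β-O, 4α-isopropenyl; epimers separable if the bias is modest); the alcohol is capped so that it neither consumes nor tethers the borane of step 5.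

Step 5
Reactants: 9 silyl ether
Product: 12 methyl 4β,6α,12-trihydroxy-5α-dauc-8-en-14-oate, via thexylboracycle 10 (not isolated), via silyl ether diol 11 (not isolated)
Conditions: thexylborane (from BH3·THF and 2,3-dimethylbut-2-ene, 1.1 equiv), THF, −20 °C → rt; H2O2, aq. NaOAc, 0 °C → rt; then citric acid, MeOH, rt
Reagents that add atoms: hydrogen peroxide, OO
Why: Cyclic hydroboration of a 1,4-diene: the borane adds first to the unhindered isopropenyl group, and the alkyl(thexyl)borane, held on the α-face by the C11–C12 tether, then adds across C5=C6 through a six-membered boracycle with boron on C6, so that H-5 and (after oxidation with retention) O-6 are both α whatever the intrinsic facial bias of the alkene; C11 is formed as a mixture that disappears in step 8, and mild acid removes the silyl ether.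

Step 6
Reactants: 12 triol ester
Product: 13 5α-dauc-8-ene-4β,6α,12,14-tetraol
Conditions: i-Bu2AlH (6 equiv), CH2Cl2, −78 → 0 °C
Reagents that add atoms: none
Why: 1,2-Reduction of the α,β-unsaturated ester by the aluminium hydride gives the primary allylic alcohol and leaves the 8,9-alkene in place.

Step 7
Reactants: 13 tetraol
Product: 14 12,14-bis(methanesulfonate) of 13
Conditions: MsCl (2.1 equiv), Et3N, CH2Cl2, −40 °C; used crude
Reagents that add atoms: methanesulfonyl chloride, CS(=O)(=O)Cl
Why: Sulfonylation at low temperature selects the two primary hydroxyls over the hindered secondary C6 hydroxyl and the tertiary C4 hydroxyl.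

Step 8
Reactants: 14 bis-mesylate
Product: 15 5α-dauc-8-ene-4β,6α-diol (jaeschkeanadiol)
Conditions: LiEt3BH (6 equiv), THF, 0 °C → rt
Reagents that add atoms: none
Why: SN2 hydride displacement of both primary sulfonates turns C12 and C14 into methyl groups (isopropyl and C8 methyl); the C6 oxygen is held as its lithium alkoxytriethylborate, which limits ring closure onto C12.

Step 9
Reactants: 15 jaeschkeanadiol
Product: 17 4β,6α-dihydroxy-5α-dauc-8-en-7-one, via 7α-allylic alcohol 16 (not isolated)
Conditions: SeO2 (0.5 equiv), t-BuOOH, CH2Cl2, rt; filtered; MnO2, CH2Cl2, rt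
Reagents that add atoms: tert-butyl hydroperoxide, CC(C)(C)OO (oxygen passed on through SeO2, O=[Se]=O)
Why: Riley oxidation (ene reaction, then [2,3] shift) attacks the ring methylene on the more substituted alkene carbon, the pattern known from C4 hydroxylation of homoallylic sterols, and MnO2 then oxidises only the allylic C7 alcohol, so the C7 configuration of 16 does not matter.

Step 10
Reactants: 17 α-hydroxy enone
Product: 18 5α-dauc-8-ene-4β,6α,7β-triol
Conditions: Me4NBH(OAc)3, MeCN/AcOH 1:1, −20 → 0 °C
Reagents that add atoms: none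
Why: Evans–Saksena directed reduction: the C6 hydroxyl exchanges onto boron and delivers hydride to the α-face of the neighbouring C7 carbonyl, giving the 7β-alcohol trans to O-6.

Step 11
Reactants: 18 triol
Product: 19 7-O-triethylsilyl ether of 18
Conditions: Et3SiCl (1.1 equiv), imidazole, CH2Cl2, −20 → 0 °C
Reagents that add atoms: chlorotriethylsilane, CC[Si](Cl)(CC)CC
Why: Silylation selects the allylic C7 hydroxyl over the C6 hydroxyl, which is shielded by the 4α-isopropyl group and the ring-fusion carbon, and over the tertiary C4 hydroxyl.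

Step 12
Reactants: 20 4-hydroxybenzoic acid
Product: 22 4-(tert-butyldimethylsilyloxy)benzoic acid, via bis-silyl compound 21 (not isolated)
Conditions: t-BuMe2SiCl (2.2 equiv), imidazole, DMF, rt; then AcOH/THF/H2O, rt
Reagents that add atoms: tert-butyldimethylsilyl chloride, CC(C)(C)[Si](C)(C)Cl
Why: Both oxygens are silylated and the labile silyl ester is then hydrolysed selectively, leaving the aryl silyl ether.

Step 13
Reactants: 19 silyl ether diol; 22 4-(tert-butyldimethylsilyloxy)benzoic acid
Product: 23 6-O-[4-(tert-butyldimethylsilyloxy)benzoyl] derivative of 19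
Conditions: DCC, DMAP, CH2Cl2, rt → 40 °C
Reagents that add atoms: none
Why: Steglich esterification acylates the only free secondary hydroxyl; the tertiary C4 hydroxyl does not react.

Step 14
Reactants: 23 ester
Product: 24 8α,9α-epoxide of 23
Conditions: mCPBA, NaHCO3, CH2Cl2, 0 °C
Reagents that add atoms: 3-chloroperbenzoic acid, OOC(=O)c1cccc(Cl)c1
Why: Prilezhaev epoxidation of the only alkene should occur on the α-face, opposite the allylic 7β-silyloxy group and the β-methyl on C1.

Step 15
Reactants: 24 epoxide
Product: 25 8α,9α-epoxy-4β,7β-dihydroxy-5α-daucan-6α-yl 4-hydroxybenzoate (target)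
Conditions: Bu4NF, AcOH (1:1, 2.5 equiv), THF, 0 °C → rt
Reagents that add atoms: none
Why: Fluoride cleaves both silyl ethers; the acetic acid buffer keeps the C7 alkoxide protonated so that acyl migration and epoxide migration are suppressed.

## Compound list

1 | 2-bromo-3-methylcyclopent-2-en-1-one | CC1=C(Br)C(=O)CC1 | starting material
2 | potassium vinyltrifluoroborate | C=C[B-](F)(F)F.[K+] | starting material
3 | 3-methyl-2-vinylcyclopent-2-en-1-one | CC1=C(C=C)C(=O)CC1 | intermediate
4 | methyl but-3-enoate | COC(=O)CC=C | starting material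
5 | methyl 2-diazobut-3-enoate | C=CC(=[N+]=[N-])C(=O)OC | intermediate
6 | methyl (1S,2S)-1-ethenyl-2-(2-methyl-5-oxocyclopent-1-en-1-yl)cyclopropane-1-carboxylate (alkenyl groups cis; not isolated) | C=C[C@@]1(C(=O)OC)C[C@H]1C2=C(C)CCC2=O | intermediate
7 | methyl (8aR)-8a-methyl-3-oxo-1,2,3,5,8,8a-hexahydroazulene-6-carboxylate (C4 ketone, 5,6- and 8,9-alkenes, C8 ester) | O=C1CC[C@]2(C)CC=C(C(=O)OC)CC=C21 | intermediate
8 | 4β-hydroxy-4α-isopropenyl adduct of 7 (not isolated) | C=C(C)[C@]1(O)CC[C@]2(C)CC=C(C(=O)OC)CC=C21 | intermediate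
9 | 4-O-trimethylsilyl ether of 8 | C=C(C)[C@]1(O[Si](C)(C)C)CC[C@]2(C)CC=C(C(=O)OC)CC=C21 | intermediate
10 | B-thexyl boracyclohexane joining C12 and C6 on the α-face, H-5 α (C11 epimers; not isolated) | CC(C3)[C@]1(O[Si](C)(C)C)CC[C@]2(C)CC=C(C(=O)OC)C[C@H](B3C(C)(C)C(C)C)[C@H]21 | intermediate
11 | 4-O-trimethylsilyl ether of 12 (not isolated) | CC(CO)[C@]1(O[Si](C)(C)C)CC[C@]2(C)CC=C(C(=O)OC)C[C@H](O)[C@H]21 | intermediate
12 | methyl 4β,6α,12-trihydroxy-5α-dauc-8-en-14-oate (C11 epimers) | CC(CO)[C@]1(O)CC[C@]2(C)CC=C(C(=O)OC)C[C@H](O)[C@H]21 | intermediate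
13 | 5α-dauc-8-ene-4β,6α,12,14-tetraol (C11 epimers) | CC(CO)[C@]1(O)CC[C@]2(C)CC=C(CO)C[C@H](O)[C@H]21 | intermediate
14 | 12,14-bis(methanesulfonate) of 13 | CC(COS(C)(=O)=O)[C@]1(O)CC[C@]2(C)CC=C(COS(C)(=O)=O)C[C@H](O)[C@H]21 | intermediate
15 | 5α-dauc-8-ene-4β,6α-diol (jaeschkeanadiol) | CC(C)[C@]1(O)CC[C@]2(C)CC=C(C)C[C@H](O)[C@H]21 | intermediate
16 | 5α-dauc-8-ene-4β,6α,7α-triol (not isolated) | CC(C)[C@]1(O)CC[C@]2(C)CC=C(C)[C@H](O)[C@H](O)[C@H]21 | intermediate
17 | 4β,6α-dihydroxy-5α-dauc-8-en-7-one | CC(C)[C@]1(O)CC[C@]2(C)CC=C(C)C(=O)[C@H](O)[C@H]21 | intermediate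
18 | 5α-dauc-8-ene-4β,6α,7β-triol | CC(C)[C@]1(O)CC[C@]2(C)CC=C(C)[C@@H](O)[C@H](O)[C@H]21 | intermediate
19 | 7-O-triethylsilyl ether of 18 | CC(C)[C@]1(O)CC[C@]2(C)CC=C(C)[C@@H](O[Si](CC)(CC)CC)[C@H](O)[C@H]21 | intermediate
20 | 4-hydroxybenzoic acid | O=C(O)c1ccc(O)cc1 | starting material
21 | tert-butyldimethylsilyl 4-(tert-butyldimethylsilyloxy)benzoate (not isolated) | CC(C)(C)[Si](C)(C)Oc1ccc(cc1)C(=O)O[Si](C)(C)C(C)(C)C | intermediate
22 | 4-(tert-butyldimethylsilyloxy)benzoic acid | CC(C)(C)[Si](C)(C)Oc1ccc(cc1)C(O)=O | intermediate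
23 | 6-O-[4-(tert-butyldimethylsilyloxy)benzoyl]-7-O-triethylsilyl-5α-dauc-8-ene-4β,6α,7β-triol | CC(C)[C@]1(O)CC[C@]2(C)CC=C(C)[C@@H](O[Si](CC)(CC)CC)[C@H](OC(=O)c3ccc(O[Si](C)(C)C(C)(C)C)cc3)[C@H]21 | intermediate
24 | 8α,9α-epoxide of 23 | CC(C)[C@]1(O)CC[C@]2(C)C[C@@H]3O[C@]3(C)[C@@H](O[Si](CC)(CC)CC)[C@H](OC(=O)c3ccc(O[Si](C)(C)C(C)(C)C)cc3)[C@H]21 | intermediate
25 | 8α,9α-epoxy-4β,7β-dihydroxy-5α-daucan-6α-yl 4-hydroxybenzoate | CC(C)[C@]1(O)CC[C@]2(C)C[C@@H]3O[C@]3(C)[C@@H](O)[C@H](OC(=O)c3ccc(O)cc3)[C@H]21 | target

## Count and risks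

Total steps: 15. Longest linear sequence: 13 (steps 1, 3–11, 13–15).

Step 3. The electron-poor dienone may react too slowly with the electrophilic carbenoid, so that carbenoid dimerisation or attack at the carbonyl oxygen competes, or the Cope stage may stall because of the inward methyl. Fallback from 3, returning at 7, with the two stages run as separate, individually known operations on an electron-rich diene: NaBH4/CeCl3·7H2O reduction of 3 gives racemic 3-methyl-2-vinylcyclopent-2-en-1-ol F1, and t-BuMe2SiCl/imidazole gives its silyl ether F2. Cyclopropanation of the terminal alkene of F2 with 5 and Rh2(S-DOSP)4 at −78 °C gives the silyloxy cis-divinylcyclopropane F3 (two C4 epimers, same cyclopropane configuration). F3 is isolated and rearranged thermally in xylene at 110–140 °C to the silyloxy cycloheptadiene F4; Bu4NF frees the allylic alcohol F5, and MnO2 oxidation merges both C4 epimers into 7.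

Step 4. The facial discrimination at C4 may be poor, since the only control element is the remote quaternary centre, whose methyl and ring-methylene substituents flank the two faces similarly. Fallback from 7, returning at 8, with catalyst control in place of substrate control: Zn(C(CH3)=CH2)2 (from the Grignard reagent and ZnCl2) is added in the presence of Ti(OiPr)4 and a chiral trans-cyclohexane-1,2-diyl bis(hydroxycamphorsulfonamide) ligand, a known type of enantioselective alkenylzinc addition to cyclic enones; the ligand enantiomer is chosen for α-face delivery, which gives 8 directly, so no new compound arises (F0).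

Step 5. The ring-forming second B–H addition to the hindered C5=C6 bond may be slow, so that intermolecular borane addition from the open β-face or reduction of the enoate competes. Fallback from 9, returning at 12, using silicon in place of boron: Ph2SiH2 with Pt2[(CH2=CHSiMe2)2O]3 in toluene at 60 °C hydrosilylates the isopropenyl group and then, intramolecularly from the α-face, the C5=C6 bond, giving the 1,1-diphenylsilacyclohexane F6. Tamao–Fleming oxidation (HBF4·OEt2, CH2Cl2; then H2O2, KF, KHCO3, THF/MeOH) converts both C–Si bonds into C–OH with retention and removes the trimethylsilyl ether, giving 12.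

## Further compounds

F1 | step 3 | 3-methyl-2-vinylcyclopent-2-en-1-ol (racemic) | CC1=C(C=C)C(O)CC1
F2 | step 3 | tert-butyldimethylsilyl ether of F1 | CC1=C(C=C)C(O[Si](C)(C)C(C)(C)C)CC1
F3 | step 3 | methyl (1S,2S)-2-[5-(tert-butyldimethylsilyloxy)-2-methylcyclopent-1-en-1-yl]-1-ethenylcyclopropane-1-carboxylate (C4 epimers) | C=C[C@@]1(C(=O)OC)C[C@H]1C2=C(C)CCC2O[Si](C)(C)C(C)(C)C
F4 | step 3 | 4-(tert-butyldimethylsilyloxy) analogue of 7 (C4 epimers, C1 as in 7) | CC(C)(C)[Si](C)(C)OC1CC[C@]2(C)CC=C(C(=O)OC)CC=C21
F5 | step 3 | 4-hydroxy analogue of 7 (C4 epimers) | OC1CC[C@]2(C)CC=C(C(=O)OC)CC=C21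
F0 | step 4 | none | none
F6 | step 5 | 1,1-diphenylsilacyclohexane joining C12 and C6 on the α-face, 4-O-trimethylsilyl ether (C11 epimers) | CC(C3)[C@]1(O[Si](C)(C)C)CC[C@]2(C)CC=C(C(=O)OC)C[C@H]([Si]3(c4ccccc4)c4ccccc4)[C@H]21
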